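**Retrosynthetic overview**
1. Target 12 ⇐ bromohydrin 11 (tertiary C3–OH exchanged for Cl through a bromonium ion) ⇐ α-bromo ketone 10 ⇐ spiro dienone 8 (C2–Br via a regiodefined enol silane, C3–CH3 by Grignard addition).
2. Ring B (formed second): Robinson spiroannulation of methyl vinyl ketone 6 onto bromo-α-cyclocitral 5 (C5–C6 Michael bond, then C1=C2 aldol); this creates the spiro carbon.
3. Ring A (formed first): C6–C11 bond by dehydrative bromonium cyclisation of the acyclic bromohydrin acetal 3 (new step).
4. C10–Br ⇐ C–O: the (S)-bromide comes from SN2 opening of the (R)-epoxide 2. That C–O bond, made by catalytic asymmetric epoxidation of citral dimethyl acetal 1, is the only reagent-controlled stereo-defining event.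
5. C6, C2 and C3 are then relayed from C10 by substrate control.

Assumption: spiro compounds carry chamigrene-type numbering (ring B = C1–C5, spiro carbon C6, ring A = C7–C11), and commercial 1 is used as its E/Z mixture because that alkene geometry is erased in step 3.

**Step 1**
Reactants: 1 citral dimethyl acetal (1,1-dimethoxy-3,7-dimethylocta-2,6-diene)
Product: 2 (3R)-3-(5,5-dimethoxy-3-methylpent-3-en-1-yl)-2,2-dimethyloxirane
Conditions: 1,2:4,5-di-O-isopropylidene-β-D-erythro-2,3-hexodiulo-2,6-pyranose (30 mol %), KHSO5 (as 2KHSO5·KHSO4·K2SO4, 1.4 equiv), K2CO3, Bu4NHSO4 (cat.), MeCN–CH2(OMe)2 / aq. Na2B4O7 buffer, pH 10.5, 0 °C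
Reagents that add atoms: potassium peroxymonosulfate, [K+].[O-]S(=O)(=O)OO
Why: Shi asymmetric epoxidation, in which the electrophilic dioxirane of the D-fructose-derived ketone oxidises only the electron-rich 6,7-alkene (the 2,3-alkene is deactivated by the allylic acetal) through the spiro transition state that gives the (R)-epoxide (about 90% ee expected for this alkene class, to be upgraded by recrystallising dibromo ketone 10 if it proves crystalline).

**Step 2**
Reactants: 2 (3R)-3-(5,5-dimethoxy-3-methylpent-3-en-1-yl)-2,2-dimethyloxirane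
Product: 3 (3S)-3-bromo-8,8-dimethoxy-2,6-dimethyloct-6-en-2-ol
Conditions: Li2NiBr4 (0.4 M in THF, 1.3 equiv), THF, 0 °C to rt; water work-up
Reagents that add atoms: dilithium tetrabromonickelate, [Li+].[Li+].[Ni+2].[Br-].[Br-].[Br-].[Br-]
Why: SN2 epoxide opening by soft, non-acidic bromide at the less substituted carbon with inversion turns the (R)-C–O carbon into the (S)-C–Br carbon, while the tertiary C–O bond stays as the alcohol.

**Step 3**
Reactants: 3 (3S)-3-bromo-8,8-dimethoxy-2,6-dimethyloct-6-en-2-ol
Product: 5 (5S)-5-bromo-2,6,6-trimethylcyclohex-2-ene-1-carbaldehyde, via dienol ether 4 (not isolated)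
Conditions: CF3SO3H (10 mol %), (CF3)2CHOH, 0.02 M, −20 °C to 0 °C; then aq. NaHCO3
Reagents that add atoms: none
Why: Proposed new method: catalytic acid in the ionising solvent converts the acetal into the nucleophilic 1-methoxydiene 4 and ionises the tertiary C–OH with help from the neighbouring bromine to a bromonium ion, whose tertiary carbon is attacked by the diene α-carbon in a chair-like six-membered transition state (Br equatorial, the C–Br stereocentre is not touched and stays S), after which the water set free hydrolyses the oxocarbenium ion to the aldehyde (5 forms as a mixture of epimers at the formyl-bearing carbon, which is planarised in step 4); the closest known reaction types are the solvolytic bromonium polyene cyclisation of enantioenriched vicinal bromochlorides in (CF3)2CHOH and the classical acid-mediated cyclisation of citral imines or enamines to α-cyclocitral.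

**Step 4**
Reactants: 5 (5S)-5-bromo-2,6,6-trimethylcyclohex-2-ene-1-carbaldehyde; 6 methyl vinyl ketone (but-3-en-2-one)
Product: 8 (6R,10S)-10-bromo-7,11,11-trimethylspiro[5.5]undeca-1,7-dien-3-one, via keto aldehyde 7 (not isolated)
Conditions: 6 (1.5 equiv), KOC(CH3)3 (0.1 equiv), t-BuOH–THF, −20 to 0 °C; then pyrrolidine (0.3 equiv), CH3CO2H (0.3 equiv), toluene, 60 °C
Reagents that add atoms: none
Why: Robinson spiroannulation (Michael addition of the aldehyde dienolate at its α-carbon, then enamine-mediated aldol condensation), in which the enone approaches the planar dienolate on the face opposite the pseudoaxial C11 methyl group and anti to the C10–Br bond, so the new CH2CH2 arm ends trans and the formyl carbon cis to bromine (6R).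

**Step 5**
Reactants: 8 (6R,10S)-10-bromo-7,11,11-trimethylspiro[5.5]undeca-1,7-dien-3-one
Product: 10 (2R,6R,10S)-2,10-dibromo-7,11,11-trimethylspiro[5.5]undec-7-en-3-one, via silyl enol ether 9 (not isolated)
Conditions: [(Ph3P)CuH]6 (5 mol %), PhMe2SiH (1.2 equiv), toluene, rt; then N-bromosuccinimide (1.05 equiv), THF, −78 to 0 °C
Reagents that add atoms: N-bromosuccinimide, O=C1CCC(=O)N1Br
Why: Copper hydride conjugate reduction gives only the C2=C3 enol silane (so bromine can enter only at C2), and bromination occurs on the face away from the axial ring A carbon C7 to give the equatorial bromide cis to C11 (2R), which is also the more stable epimer, as in the 2α-bromination of 3-keto-5α-steroids.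

**Step 6**
Reactants: 10 (2R,6R,10S)-2,10-dibromo-7,11,11-trimethylspiro[5.5]undec-7-en-3-one
Product: 11 (2R,6R,10S)-2,10-dibromo-3,7,11,11-tetramethylspiro[5.5]undec-7-en-3-ol
Conditions: CH3MgBr (1.2 equiv), Et2O–toluene, −78 °C; water quench at −78 °C
Reagents that add atoms: methylmagnesium bromide, C[Mg]Br
Why: Grignard 1,2-addition to the unhindered, α-bromo-activated ketone at low temperature (cold quench prevents epoxide formation) leaves C2 untouched, and both C3 epimers are carried on because step 7 passes through a common ion.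

**Step 7**
Reactants: 11 (2R,6R,10S)-2,10-dibromo-3,7,11,11-tetramethylspiro[5.5]undec-7-en-3-ol
Product: 12 (2R,3R,6R,10S)-2,10-dibromo-3-chloro-3,7,11,11-tetramethylspiro[5.5]undec-7-ene
Conditions: 1-chloro-N,N,2-trimethylprop-1-en-1-amine (1.5 equiv), CH2Cl2, 0 °C to rt
Reagents that add atoms: 1-chloro-N,N,2-trimethylprop-1-en-1-amine, CC(C)=C(Cl)N(C)C
Why: Neutral deoxychlorination of a tertiary alcohol with an α-chloroenamine, in which the alkoxyiminium ion ionises, the C2 bromine bridges from its own face to a bromonium ion, and chloride opens it at the tertiary carbon anti to bromine, setting C3 as R (trans Br/Cl) from either C3 epimer without acid that would attack the ring A alkene.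

**Compound list**
1 | citral dimethyl acetal, 1,1-dimethoxy-3,7-dimethylocta-2,6-diene (E/Z mixture) | COC(OC)C=C(C)CCC=C(C)C | starting material
2 | (3R)-3-(5,5-dimethoxy-3-methylpent-3-en-1-yl)-2,2-dimethyloxirane (E/Z mixture at the remaining alkene) | COC(OC)C=C(C)CC[C@H]1OC1(C)C | intermediate
3 | (3S)-3-bromo-8,8-dimethoxy-2,6-dimethyloct-6-en-2-ol (E/Z mixture) | COC(OC)C=C(C)CC[C@H](Br)C(C)(C)O | intermediate
4 | (3S)-3-bromo-8-methoxy-2,6-dimethylocta-5,7-dien-2-ol (dienol ether, alkene isomers in equilibrium, not isolated) | COC=CC(C)=CC[C@H](Br)C(C)(C)O | intermediate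
5 | (5S)-5-bromo-2,6,6-trimethylcyclohex-2-ene-1-carbaldehyde (both epimers at C1 of the ring, SMILES leaves that centre open) | O=CC1C(C)=CC[C@H](Br)C1(C)C | intermediate
6 | methyl vinyl ketone (but-3-en-2-one) | CC(=O)C=C | starting material
7 | (1R,5S)-5-bromo-2,6,6-trimethyl-1-(3-oxobutyl)cyclohex-2-ene-1-carbaldehyde (not isolated) | CC1=CC[C@H](Br)C(C)(C)[C@@]1(C=O)CCC(C)=O | intermediate
8 | (6R,10S)-10-bromo-7,11,11-trimethylspiro[5.5]undeca-1,7-dien-3-one | CC1=CC[C@H](Br)C(C)(C)[C@@]12CCC(=O)C=C2 | intermediate
9 | [(6R,10S)-10-bromo-7,11,11-trimethylspiro[5.5]undeca-2,7-dien-3-yl]oxy-dimethyl-phenylsilane (not isolated) | CC1=CC[C@H](Br)C(C)(C)[C@@]12CCC(O[Si](C)(C)c3ccccc3)=CC2 | intermediate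
10 | (2R,6R,10S)-2,10-dibromo-7,11,11-trimethylspiro[5.5]undec-7-en-3-one | CC1=CC[C@H](Br)C(C)(C)[C@@]12CCC(=O)[C@H](Br)C2 | intermediate
11 | (2R,6R,10S)-2,10-dibromo-3,7,11,11-tetramethylspiro[5.5]undec-7-en-3-ol (both C3 epimers, SMILES leaves C3 open) | CC1=CC[C@H](Br)C(C)(C)[C@@]12CCC(C)(O)[C@H](Br)C2 | intermediate
12 | (2R,3R,6R,10S)-2,10-dibromo-3-chloro-3,7,11,11-tetramethylspiro[5.5]undec-7-ene | CC1=CC[C@H](Br)C(C)(C)[C@@]12CC[C@@](C)(Cl)[C@H](Br)C2 | target

**Step count**
Total: 7 steps. Longest linear sequence: 7 steps (1 to 12); 6 enters in step 4.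

**Three steps most likely to fail**

Step 3 (the proposed new step). The ionised bromohydrin may lose a proton or undergo a hydride shift before the short-lived dienol ether captures it, and exocyclic alkene isomers may form. The fallback uses known chemistry, sets out from 3 and returns at 5. The acetal is hydrolysed (aqueous oxalic acid, THF) to (6S)-6-bromo-7-hydroxy-3,7-dimethyloct-2-enal F1, which is reduced with NaBH4/CeCl3·7H2O to (6S)-6-bromo-3,7-dimethyloct-2-ene-1,7-diol F2. The primary hydroxyl is acetylated (Ac2O, pyridine) to (6S)-6-bromo-7-hydroxy-3,7-dimethyloct-2-en-1-yl acetate F3, and the tertiary alcohol is converted with the chloroenamine of step 7 into the vicinal bromochloride (6S)-6-bromo-7-chloro-3,7-dimethyloct-2-en-1-yl acetate F4. Solvolysis of this in (CF3)2CHOH, the established bromochloride-initiated bromonium polyene cyclisation with an alkene terminator, gives [(5S)-5-bromo-2,6,6-trimethylcyclohex-2-en-1-yl]methyl acetate F5. K2CO3 in MeOH then gives [(5S)-5-bromo-2,6,6-trimethylcyclohex-2-en-1-yl]methanol F6, and Dess–Martin periodinane oxidation returns aldehyde 5.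

Step 4. The new quaternary carbon sits between a gem-dimethyl carbon and a trisubstituted alkene, so conjugate addition may be slow, go to the γ-carbon of the dienolate, or be accompanied by loss of HBr; face selectivity may also be incomplete. The fallback sets out from 5 and returns at 7. It replaces conjugate addition by enolate alkylation: deprotonation with KN(SiMe3)2 at −78 °C and C-alkylation with 2-(2-iodoethyl)-2-methyl-1,3-dioxolane gives (1R,5S)-5-bromo-2,6,6-trimethyl-1-[2-(2-methyl-1,3-dioxolan-2-yl)ethyl]cyclohex-2-ene-1-carbaldehyde F7. Aqueous HCl in THF then unmasks keto aldehyde 7, which is closed to 8 with pyrrolidine and CH3CO2H as before.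

Step 7. If the equatorial bromine does not bridge, chloride enters axially (C3 epimer) or the cation eliminates; the wanted product needs opening at the tertiary carbon through a twist-boat. The fallback sets out from 8 and returns at 12, and makes both ring B carbon–halogen bonds by alkene bromochlorination instead. Conjugate reduction of 8 with LiBH(s-Bu)3 and trapping of the enolate with PhNTf2 gives (6R,10S)-10-bromo-7,11,11-trimethylspiro[5.5]undeca-2,7-dien-3-yl trifluoromethanesulfonate F8. Me2CuLi converts this into (6R,10S)-10-bromo-3,7,11,11-tetramethylspiro[5.5]undeca-2,7-diene F9. N-bromosuccinimide with Me3SiCl in CH2Cl2 at −78 °C then adds bromine and chlorine across the less hindered ring B alkene (chloride at the tertiary carbon, anti) to give 12.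

**Further compounds**
F1 | step 3 | (6S)-6-bromo-7-hydroxy-3,7-dimethyloct-2-enal | O=CC=C(C)CC[C@H](Br)C(C)(C)O
F2 | step 3 | (6S)-6-bromo-3,7-dimethyloct-2-ene-1,7-diol | OCC=C(C)CC[C@H](Br)C(C)(C)O
F3 | step 3 | (6S)-6-bromo-7-hydroxy-3,7-dimethyloct-2-en-1-yl acetate | CC(=O)OCC=C(C)CC[C@H](Br)C(C)(C)O
F4 | step 3 | (6S)-6-bromo-7-chloro-3,7-dimethyloct-2-en-1-yl acetate | CC(=O)OCC=C(C)CC[C@H](Br)C(C)(C)Cl
F5 | step 3 | [(5S)-5-bromo-2,6,6-trimethylcyclohex-2-en-1-yl]methyl acetate | CC(=O)OCC1C(C)=CC[C@H](Br)C1(C)C
F6 | step 3 | [(5S)-5-bromo-2,6,6-trimethylcyclohex-2-en-1-yl]methanol | OCC1C(C)=CC[C@H](Br)C1(C)C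
F7 | step 4 | (1R,5S)-5-bromo-2,6,6-trimethyl-1-[2-(2-methyl-1,3-dioxolan-2-yl)ethyl]cyclohex-2-ene-1-carbaldehyde | CC1=CC[C@H](Br)C(C)(C)[C@@]1(C=O)CCC2(C)OCCO2
F8 | step 7 | (6R,10S)-10-bromo-7,11,11-trimethylspiro[5.5]undeca-2,7-dien-3-yl trifluoromethanesulfonate | CC1=CC[C@H](Br)C(C)(C)[C@@]12CCC(OS(=O)(=O)C(F)(F)F)=CC2
F9 | step 7 | (6R,10S)-10-bromo-3,7,11,11-tetramethylspiro[5.5]undeca-2,7-diene | CC1=CC[C@H](Br)C(C)(C)[C@@]12CCC(C)=CC2
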